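The readings were generated by integration with made-up constants, noise included.

The ratio of target to isomer of the product, each as a fraction of the charge, is what two peaks give directly in this flask, and we measure it from even odds, a ratio of one, where both hold the same fraction.

| setting | Tuesday's | flask |
|---|---|---|
| starting material | 0.50 M | 0.50 M |
| partner | 2 equiv | 2.00 equiv |
| remark | the very flask that is asked about, followed so far |  |
| time |  | 25 h |

Tuesday's run (percent of the starting material charged)

| time / h | target / % | isomer of the product / % |
|---|---|---|
| 0.417 | 2.2 | 0.3 |
| 0.667 | 5.0 | 0.7 |
| 1.00 | 7.8 | 0.8 |
| 1.33 | 12.6 | 0.4 |
| 2.00 | 19.5 | 1.3 |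
| 3.00 | 27.1 | 3.2 |
| 5.00 | 32.7 | 3.4 |

(each reading ± 0.5 percentage points)

- in percentages every species weighs as the starting material in it: one side product B counts as two
- steps that have been proposed: intermediate -> decomposed reagent; starting material + intermediate -> side product B; intermediate -> side product A; intermediate <-> isomer of the product; starting material + partner -> intermediate + by-product; intermediate <-> target

- share of target in target plus isomer of the product at 40 min
- share of target in target plus isomer of the product at 25 h

For even odds at 40 min, the isomer readings up to 2.00 h would have to sum as high as the target readings. Each is close to its scatter of 0.5 percentage points, so we pool them into the early odds, our reading of the split under kinetic control: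

early odds = sum of target fractions / sum of isomer fractions = 13.5

share = odds / (1 + odds) = 93.1%

For even odds at 25 h, target would have to sink to the isomer's level. The last reading, at 5.00 h, stands at odds of 9.62, so with the isomer held there, target would need a half-life of

(25 h − 5.00 h) × ln(2) / ln(9.62) = 6.12 h

Yet that last target reading is still higher than the one before, and its odds are lower than the early odds, so we commit to a share at 25 h above even but under 93.1%.

The forecast gives 92% and 62%, the second “very uncertain”. The flask gives 92.4% at 40 min and 68.1% at 25 h.

    intermediate → decomposed reagent (k = 0.152 h⁻¹)
    starting material + intermediate → side product B (k = 0.254 M⁻¹ h⁻¹)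
    intermediate → side product A (k = 0.120 h⁻¹)
    intermediate ⇌ isomer of the product (K = 249, k = 0.0253 h⁻¹)
    starting material + partner → intermediate + by-product (k = 1.13 M⁻¹ h⁻¹)
    intermediate ⇌ target (K = 2.70, k = 0.318 h⁻¹)

In this flask, intermediate was made 1.78 times as fast as it was used up at 0.676 h, and by 2.50 h target stood at 23.6% with starting material at 12.3%. With starting material at 0.0265% at 12.5 h, target went from 25.8% to 13.6% by 25 h while side product A rose to 30.3% and the isomer from 5.13% to 6.39%, taking the odds over that stretch from 5.03 to 2.13. In the neighbour charged with 0.12 M of starting material, the early odds of 13.5 again give 93.1% at 40 min; the computed share there is 92.4%, and 73.2% at 25 h.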